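**Retrosynthetic overview**

1. Rings: A is the 4-hydroxyphenyl on the oxolane, B the trisubstituted phenol, C the 4-hydroxyphenyl of the side chain. The strategy rests on the chain ring B C3'–CH(CH3)–CH2–ring C standing ortho to the ring B phenol oxygen at C4'. This unit is a 2-aryl-3-methyl-2,3-dihydrobenzofuran whose O–C2 bond has been cut, so the side-chain stereocentre is made as C3 of that temporary ring and C2 ends as the CH2 group.
2. The dihydrobenzofuran comes from an enantioselective rhodium-carbene insertion into the O–CH2 group of aryldiazoacetate 6 (C3–C2 bond and ring closure). The cis ester from Rh2(S-PTTL)4 already has the C3 configuration needed, so it is not epimerised before ester → CH3 and ionic O–C2 cleavage.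
3. The oxolane is cut at an O–C(aryl) bond (acid cyclodehydration of a 1,4-diol under thermodynamic control) and at the C–ring B bond (aryllithium from bromide 12 plus lactone 20).
4. Lactone 20 carries the cis-dimethyl pair and the absolute sense of the oxolane. It comes from meso-2,3-dimethylsuccinic anhydride by rhodium-catalysed enantioselective arylation and Felkin–Anh reduction.
5. Ring order: dihydrobenzofuran (step 5, opened in step 9), lactone (step 13), oxolane (step 16), then debenzylation.

Key step: step 5

Remark: Rh2(S-PTTL)4 is taken to give the (2R,3S)-cis ester, as in this class of 2-(benzyloxy)phenyl diazoacetates, and the phosphoramidite antipode in step 12 is the one that leads to the (2R,3S)-acid; if the sense of step 5 proves opposite, the antipodal catalyst is used and nothing else changes.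

**Route**

Step 1
Reactants: 1 2-hydroxyphenylacetic acid
Product: 2 methyl 2-(2-hydroxyphenyl)acetate
Conditions: MeOH, H2SO4 (cat.), reflux
Reagents that add atoms: methanol, CO
Why: Fischer esterification of the aliphatic acid gives the ester needed for the later diazo transfer.

Step 2
Reactants: 2 methyl 2-(2-hydroxyphenyl)acetate
Product: 3 methyl 2-(5-bromo-2-hydroxyphenyl)acetate
Conditions: N-bromosuccinimide (1.0 equiv), MeCN, 0 °C, dark
Reagents that add atoms: N-bromosuccinimide, O=C1CCC(=O)N1Br
Why: Electrophilic aromatic bromination of the phenol should go para to the hydroxyl group, the position that later carries the oxolane.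

Step 3
Reactants: 3 methyl 2-(5-bromo-2-hydroxyphenyl)acetate; 4 4-(benzyloxy)benzyl chloride
Product: 5 methyl 2-[5-bromo-2-{[4-(benzyloxy)phenyl]methoxy}phenyl]acetate
Conditions: K2CO3, KI (cat.), DMF, 50 °C
Reagents that add atoms: none
Why: Williamson ether synthesis (SN2 of the phenoxide on the benzylic halide with iodide catalysis); K2CO3 is too weak to deprotonate the ester α-carbon.

Step 4
Reactants: 5 methyl 2-[5-bromo-2-{[4-(benzyloxy)phenyl]methoxy}phenyl]acetate
Product: 6 methyl 2-[5-bromo-2-{[4-(benzyloxy)phenyl]methoxy}phenyl]-2-diazoacetate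
Conditions: 4-acetamidobenzenesulfonyl azide, DBU, MeCN, 0 °C → rt
Reagents that add atoms: 4-acetamidobenzenesulfonyl azide, CC(=O)Nc1ccc(cc1)S(=O)(=O)N=[N+]=[N-]
Why: Regitz diazo transfer to the CH2 group activated by both the aryl ring and the ester is the standard entry to aryldiazoacetates.

Step 5
Reactants: 6 methyl 2-[5-bromo-2-{[4-(benzyloxy)phenyl]methoxy}phenyl]-2-diazoacetate
Product: 7 methyl (2R,3S)-2-[4-(benzyloxy)phenyl]-5-bromo-2,3-dihydro-1-benzofuran-3-carboxylate (cis)
Conditions: Rh2(S-PTTL)4 (1 mol %; PTTL = N-phthaloyl-tert-leucinate), toluene, −60 °C, slow addition of 6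
Reagents that add atoms: none
Why: Rh2(S-PTTL)4 (divalent rhodium) takes N2 from 6 to give an aryl/ester rhodium carbene, which inserts into a C–H bond of the ArO–CH2 group five atoms away through a concerted, asynchronous three-centre transition state with hydride-shift character. The closest known reaction type is the enantioselective intramolecular C–H insertion of 2-(benzyloxy)phenyl diazoacetates with dirhodium N-phthaloyl amino-acid carboxylates, which gives cis-2-aryl-2,3-dihydrobenzofuran-3-carboxylates. The one ring closed is the five-membered O-heterocycle, formed by 1,5 C–H insertion, that is by making the C3–C2 bond between the carbene carbon and the ether CH2 carbon. C2 is set by the choice between the two enantiotopic benzylic hydrogens and C3 by the carbene face that is presented, both under control of the chiral phthalimido carboxylate wall of the catalyst, and the cis ester is the kinetic product with this catalyst class; only C3 (S) is carried to the target. The step needs 1,5-insertion to win over aromatic cycloaddition, carbene dimerisation and reaction at the distant PhCH2–O group; the ether oxygen and the 4-alkoxyphenyl ring activate the proximal C–H bond, which is the only one that can reach the carbene in a five-membered transition state, and slow addition at low temperature keeps the diazo concentration low. The minor trans ester is removed by chromatography and base is kept away, because any C3 epimer would end as the wrong side-chain enantiomer.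

Step 6
Reactants: 7 methyl (2R,3S)-2-[4-(benzyloxy)phenyl]-5-bromo-2,3-dihydro-1-benzofuran-3-carboxylate
Product: 8 [(2R,3R)-2-[4-(benzyloxy)phenyl]-5-bromo-2,3-dihydro-1-benzofuran-3-yl]methanol (cis; descriptor at C3 changes, geometry does not)
Conditions: i-Bu2AlH (2.5 equiv), CH2Cl2, −78 °C; aq. KNaC4H4O6
Reagents that add atoms: none
Why: Ester reduction by the Lewis-acidic, non-basic aluminium hydride at low temperature should not enolise the cis ester, so C3 is kept, and the aryl bromide is inert.

Step 7
Reactants: 8 [(2R,3R)-2-[4-(benzyloxy)phenyl]-5-bromo-2,3-dihydro-1-benzofuran-3-yl]methanol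
Product: 9 [(2R,3R)-2-[4-(benzyloxy)phenyl]-5-bromo-2,3-dihydro-1-benzofuran-3-yl]methyl 4-methylbenzenesulfonate
Conditions: p-toluenesulfonyl chloride, Et3N, DMAP (cat.), CH2Cl2, 0 °C → rt
Reagents that add atoms: p-toluenesulfonyl chloride, Cc1ccc(cc1)S(=O)(=O)Cl
Why: Sulfonylation of the primary alcohol turns it into a leaving group without touching either stereocentre.

Step 8
Reactants: 9 [(2R,3R)-2-[4-(benzyloxy)phenyl]-5-bromo-2,3-dihydro-1-benzofuran-3-yl]methyl 4-methylbenzenesulfonate
Product: 10 (2R,3S)-2-[4-(benzyloxy)phenyl]-5-bromo-3-methyl-2,3-dihydro-1-benzofuran (cis)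
Conditions: LiBHEt3, THF, 0 °C → rt
Reagents that add atoms: none
Why: SN2 displacement of the primary tosylate by hydride gives the methyl group; the reaction occurs at the exocyclic CH2 only and the aryl bromide does not react.

Step 9
Reactants: 10 (2R,3S)-2-[4-(benzyloxy)phenyl]-5-bromo-3-methyl-2,3-dihydro-1-benzofuran
Product: 11 2-[(2R)-1-[4-(benzyloxy)phenyl]propan-2-yl]-4-bromophenol
Conditions: Et3SiH (10 equiv), CF3CO2H, CH2Cl2, −20 → 0 °C
Reagents that add atoms: none
Why: Ionic hydrogenation: protonation of the ring oxygen and heterolysis of the O–C2 bond give a 4-(benzyloxy)benzylic cation with the phenol as leaving group, and the large excess of silane should deliver hydride before the cation can lose a proton or shift a hydride, so C2 becomes CH2 and the former C3 keeps its configuration (now R by descriptor).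

Step 10
Reactants: 11 2-[(2R)-1-[4-(benzyloxy)phenyl]propan-2-yl]-4-bromophenol
Product: 12 1-(benzyloxy)-2-[(2R)-1-[4-(benzyloxy)phenyl]propan-2-yl]-4-bromobenzene
Conditions: benzyl bromide, K2CO3, DMF, rt
Reagents that add atoms: benzyl bromide, BrCc1ccccc1
Why: Williamson etherification masks the new phenol so that the bromide can be lithiated.

Step 11
Reactants: 13 meso-2,3-dimethylsuccinic acid
Product: 14 cis-2,3-dimethylsuccinic anhydride ((3R,4S)-3,4-dimethyloxolane-2,5-dione, meso)
Conditions: acetyl chloride, reflux; evaporation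
Reagents that add atoms: none
Why: Cyclodehydration with an acid chloride in the absence of base gives the cis anhydride without epimerisation to the trans isomer.

Step 12
Reactants: 14 cis-2,3-dimethylsuccinic anhydride; 15 1-(benzyloxy)-4-bromobenzene
Product: 18 (2R,3S)-4-[4-(benzyloxy)phenyl]-2,3-dimethyl-4-oxobutanoic acid, via 4-(benzyloxy)phenyllithium 16 (not isolated), via 4-(benzyloxy)phenylzinc triflate 17 (not isolated)
Conditions: 15, n-BuLi, THF, −78 °C; Zn(OTf)2, −78 °C → rt; then 14, [Rh(cod)Cl]2 (2.5 mol %), TADDOL-derived N,N-dimethylphosphoramidite (10 mol %; the antipode that furnishes the (2R,3S)-acid), THF, 50 °C; 1 M HCl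
Reagents that add atoms: none
Why: Bromine–lithium exchange and transmetalation give the arylzinc reagent, and the phosphoramidite complex of monovalent rhodium inserts into one of the two enantiotopic C(O)–O bonds of the meso anhydride before transmetalation and reductive elimination (enantioselective acyl cross-coupling, a desymmetrisation known for this anhydride with arylzinc reagents), so both methyl centres come from the meso substrate and the ligand only decides which carbonyl becomes the ketone.

Step 13
Reactants: 18 (2R,3S)-4-[4-(benzyloxy)phenyl]-2,3-dimethyl-4-oxobutanoic acid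
Product: 20 (3R,4S,5S)-5-[4-(benzyloxy)phenyl]-3,4-dimethyloxolan-2-one, via (2R,3S,4S)-hydroxy acid 19 (not isolated)
Conditions: LiBH(s-Bu)3 (2.2 equiv), THF, −78 °C; 2 M HCl; TsOH (cat.), CH2Cl2, rt
Reagents that add atoms: none
Why: Felkin–Anh reduction: the bulky hydride attacks the aryl ketone anti to the branched CH(CH3)CO2Li group and so should set C4 as S (4,5-trans in the lactone), after which acid closes the γ-lactone; a C5 epimer, if carried along, is corrected in step 16.

Step 14
Reactants: 12 1-(benzyloxy)-2-[(2R)-1-[4-(benzyloxy)phenyl]propan-2-yl]-4-bromobenzene; 20 (3R,4S,5S)-5-[4-(benzyloxy)phenyl]-3,4-dimethyloxolan-2-one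
Product: 22 (3R,4S,5S)-2-{4-(benzyloxy)-3-[(2R)-1-[4-(benzyloxy)phenyl]propan-2-yl]phenyl}-5-[4-(benzyloxy)phenyl]-3,4-dimethyloxolan-2-ol (hemiketal; both C2 epimers), via aryllithium 21 (not isolated)
Conditions: 12, n-BuLi (1.0 equiv), THF, −78 °C; then 20 (1.1 equiv), −78 °C; aq. NH4Cl
Reagents that add atoms: none
Why: Bromine–lithium exchange followed by 1,2-addition of the aryllithium to the lactone carbonyl; the tetrahedral lithium alkoxide persists at −78 °C, so the reaction should stop after one addition and give the hemiketal.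

Step 15
Reactants: 22 hemiketal
Product: 23 (1S,2S,3R,4RS)-1-[4-(benzyloxy)phenyl]-4-{4-(benzyloxy)-3-[(2R)-1-[4-(benzyloxy)phenyl]propan-2-yl]phenyl}-2,3-dimethylbutane-1,4-diol
Conditions: LiAlH4, THF, 0 °C; then H2O
Reagents that add atoms: none
Why: Hydride reduction of the open hydroxy-ketone form of the hemiketal gives the 1,4-diol; the configuration of the new carbinol carbon is of no consequence because it is ionised in step 16.

Step 16
Reactants: 23 1,4-diol
Product: 24 (2S,3S,4R,5R)-2-[4-(benzyloxy)phenyl]-5-{4-(benzyloxy)-3-[(2R)-1-[4-(benzyloxy)phenyl]propan-2-yl]phenyl}-3,4-dimethyloxolane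
Conditions: BF3·OEt2 (0.3 equiv), CH2Cl2, −20 °C → rt
Reagents that add atoms: none
Why: Acid-catalysed SN1 cycloetherification: either carbinol ionises to a 4-alkoxybenzylic cation that the other hydroxyl traps in a 5-exo closure, and because both aryl-bearing C–O bonds of the product stay ionisable the mixture should settle under thermodynamic control on the isomer with each aryl trans to its neighbouring methyl (2,3-trans-3,4-cis-4,5-trans), the methyl-bearing carbons and the side-chain centre not being touched.

Step 17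
Reactants: 24 tris(benzyl ether)
Product: 25 4-[(2S,3S,4R,5R)-5-{4-hydroxy-3-[(2R)-1-(4-hydroxyphenyl)propan-2-yl]phenyl}-3,4-dimethyloxolan-2-yl]phenol (target)
Conditions: H2 (1 atm), Pd/C (10 %), EtOAc–MeOH, rt, stopped at full debenzylation
Reagents that add atoms: none
Why: Catalytic hydrogenolysis of the three aryl benzyl ethers, which cleave faster than the cyclic dibenzylic ether under these mild conditions, frees the three phenols without touching a stereocentre.

**Compound list**

1 | 2-hydroxyphenylacetic acid | OC(=O)Cc1ccccc1O | starting material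
2 | methyl 2-(2-hydroxyphenyl)acetate | COC(=O)Cc1ccccc1O | intermediate
3 | methyl 2-(5-bromo-2-hydroxyphenyl)acetate | COC(=O)Cc1cc(Br)ccc1O | intermediate
4 | 4-(benzyloxy)benzyl chloride | ClCc1ccc(OCc2ccccc2)cc1 | starting material
5 | methyl 2-[5-bromo-2-{[4-(benzyloxy)phenyl]methoxy}phenyl]acetate | COC(=O)Cc1cc(Br)ccc1OCc1ccc(OCc2ccccc2)cc1 | intermediate
6 | methyl 2-[5-bromo-2-{[4-(benzyloxy)phenyl]methoxy}phenyl]-2-diazoacetate | COC(=O)C(=[N+]=[N-])c1cc(Br)ccc1OCc1ccc(OCc2ccccc2)cc1 | intermediate
7 | methyl (2R,3S)-2-[4-(benzyloxy)phenyl]-5-bromo-2,3-dihydro-1-benzofuran-3-carboxylate (cis) | COC(=O)[C@@H]1[C@H](c2ccc(OCc3ccccc3)cc2)Oc2ccc(Br)cc21 | intermediate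
8 | [(2R,3R)-2-[4-(benzyloxy)phenyl]-5-bromo-2,3-dihydro-1-benzofuran-3-yl]methanol (cis) | OC[C@@H]1[C@H](c2ccc(OCc3ccccc3)cc2)Oc2ccc(Br)cc21 | intermediate
9 | [(2R,3R)-2-[4-(benzyloxy)phenyl]-5-bromo-2,3-dihydro-1-benzofuran-3-yl]methyl 4-methylbenzenesulfonate | Cc1ccc(cc1)S(=O)(=O)OC[C@@H]1[C@H](c2ccc(OCc3ccccc3)cc2)Oc2ccc(Br)cc21 | intermediate
10 | (2R,3S)-2-[4-(benzyloxy)phenyl]-5-bromo-3-methyl-2,3-dihydro-1-benzofuran (cis) | C[C@@H]1[C@H](c2ccc(OCc3ccccc3)cc2)Oc2ccc(Br)cc21 | intermediate
11 | 2-[(2R)-1-[4-(benzyloxy)phenyl]propan-2-yl]-4-bromophenol | C[C@H](Cc1ccc(OCc2ccccc2)cc1)c1cc(Br)ccc1O | intermediate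
12 | 1-(benzyloxy)-2-[(2R)-1-[4-(benzyloxy)phenyl]propan-2-yl]-4-bromobenzene | C[C@H](Cc1ccc(OCc2ccccc2)cc1)c1cc(Br)ccc1OCc1ccccc1 | intermediate
13 | meso-2,3-dimethylsuccinic acid | C[C@@H](C(=O)O)[C@H](C)C(=O)O | starting material
14 | cis-2,3-dimethylsuccinic anhydride | C[C@@H]1[C@H](C)C(=O)OC1=O | intermediate
15 | 1-(benzyloxy)-4-bromobenzene | Brc1ccc(OCc2ccccc2)cc1 | starting material
16 | 4-(benzyloxy)phenyllithium (not isolated) | [Li]c1ccc(OCc2ccccc2)cc1 | intermediate
17 | 4-(benzyloxy)phenylzinc triflate (not isolated) | FC(F)(F)S(=O)(=O)O[Zn]c1ccc(OCc2ccccc2)cc1 | intermediate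
18 | (2R,3S)-4-[4-(benzyloxy)phenyl]-2,3-dimethyl-4-oxobutanoic acid | C[C@@H](C(=O)O)[C@H](C)C(=O)c1ccc(OCc2ccccc2)cc1 | intermediate
19 | (2R,3S,4S)-4-[4-(benzyloxy)phenyl]-4-hydroxy-2,3-dimethylbutanoic acid (not isolated) | C[C@@H](C(=O)O)[C@H](C)[C@H](O)c1ccc(OCc2ccccc2)cc1 | intermediate
20 | (3R,4S,5S)-5-[4-(benzyloxy)phenyl]-3,4-dimethyloxolan-2-one | C[C@@H]1[C@H](C)[C@@H](c2ccc(OCc3ccccc3)cc2)OC1=O | intermediate
21 | {4-(benzyloxy)-3-[(2R)-1-[4-(benzyloxy)phenyl]propan-2-yl]phenyl}lithium (not isolated) | C[C@H](Cc1ccc(OCc2ccccc2)cc1)c1cc([Li])ccc1OCc1ccccc1 | intermediate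
22 | (3R,4S,5S)-2-{4-(benzyloxy)-3-[(2R)-1-[4-(benzyloxy)phenyl]propan-2-yl]phenyl}-5-[4-(benzyloxy)phenyl]-3,4-dimethyloxolan-2-ol (both C2 epimers) | C[C@@H]1[C@H](C)[C@@H](c2ccc(OCc3ccccc3)cc2)OC1(O)c1ccc(OCc2ccccc2)c(c1)[C@H](C)Cc1ccc(OCc2ccccc2)cc1 | intermediate
23 | (1S,2S,3R,4RS)-1-[4-(benzyloxy)phenyl]-4-{4-(benzyloxy)-3-[(2R)-1-[4-(benzyloxy)phenyl]propan-2-yl]phenyl}-2,3-dimethylbutane-1,4-diol | C[C@@H](C(O)c1ccc(OCc2ccccc2)c(c1)[C@H](C)Cc1ccc(OCc2ccccc2)cc1)[C@H](C)[C@H](O)c1ccc(OCc2ccccc2)cc1 | intermediate
24 | (2S,3S,4R,5R)-2-[4-(benzyloxy)phenyl]-5-{4-(benzyloxy)-3-[(2R)-1-[4-(benzyloxy)phenyl]propan-2-yl]phenyl}-3,4-dimethyloxolane | C[C@@H]1[C@H](C)[C@@H](c2ccc(OCc3ccccc3)cc2)O[C@H]1c1ccc(OCc2ccccc2)c(c1)[C@H](C)Cc1ccc(OCc2ccccc2)cc1 | intermediate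
25 | 4-[(2S,3S,4R,5R)-5-{4-hydroxy-3-[(2R)-1-(4-hydroxyphenyl)propan-2-yl]phenyl}-3,4-dimethyloxolan-2-yl]phenol | C[C@@H]1[C@H](C)[C@@H](c2ccc(O)cc2)O[C@H]1c1ccc(O)c([C@H](C)Cc2ccc(O)cc2)c1 | target

**Step count and risks**

Total step count: 17. Longest linear sequence: 14 steps (steps 1–10 and 14–17); the lactone branch (steps 11–13) joins at step 14.

Steps most likely to fail:

Step 5. The enantiotopic C–H bonds may be told apart too poorly, the carbene may leak into aromatic cycloaddition or dimerisation, and any trans ester or base-induced epimerisation erodes C3 directly. The fallback sets the side-chain centre by auxiliary-controlled enolate alkylation and needs no carbene and no ring opening. It sets out from 3 and comes back at 12. Benzylation of 3 (benzyl bromide, K2CO3) gives methyl 2-[2-(benzyloxy)-5-bromophenyl]acetate F1, and saponification (LiOH, THF–H2O) gives 2-[2-(benzyloxy)-5-bromophenyl]acetic acid F2. Activation with pivaloyl chloride and Et3N and acylation of lithiated (R)-4-benzyloxazolidin-2-one give the imide F3. Its chelated Z-enolate (NaN(SiMe3)2, THF, −78 °C) should be alkylated by chloride 4 in the presence of NaI on the face away from the auxiliary benzyl group, giving the (2R)-alkylated imide F4 (Evans alkylation). LiBH4 removes the auxiliary reductively to give the alcohol F5, tosylation gives the tosylate F6, and LiBHEt3 turns CH2OTs into CH3 to give 12.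

Step 9. The benzylic cation may shift a hydride from, or lose the proton of, the neighbouring methyl-bearing carbon before the silane reaches it, which would erode the side-chain configuration, and the acid may cleave the aryl benzyl ether. The fallback cleaves the O–C2 bond on a metal surface without a free cation. It sets out from 10 and comes back at 12. Hydrogenolysis of 10 (H2, Pd/C, AcOH, 4 atm) should cut the benzylic O–C2 bond together with the benzyl ether and the C–Br bond to give 2-[(2R)-1-(4-hydroxyphenyl)propan-2-yl]phenol F7. Double benzylation (benzyl bromide, K2CO3, DMF) gives 1-(benzyloxy)-2-[(2R)-1-[4-(benzyloxy)phenyl]propan-2-yl]benzene F8. N-bromosuccinimide in MeCN should brominate the free position para to the ring B ether oxygen in preference to the ortho positions of ring C and give 12.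

Step 16. The mixture of epimers at the two aryl-bearing carbons may not converge, and proton loss from the benzylic cations to styrenes would scramble the methyl-bearing carbons. Direct silane reduction of hemiketal 22 is not a remedy, because hydride would add to the cyclic oxocarbenium ion anti to the two methyl groups and place ring B cis to them. The fallback forms the C–ring B bond last and under kinetic control, by adding an aryl nucleophile to the cyclic oxocarbenium ion anti to the neighbouring methyl group. It sets out from 20 and from aryllithium 21 and comes back at 24. Reduction of 20 (i-Bu2AlH, CH2Cl2, −78 °C) gives the lactol F9, and benzenesulfinic acid with CaCl2 in CH2Cl2 gives the 2-(benzenesulfonyl)oxolane F10. Aryllithium 21 and ZnBr2 give the arylzinc bromide F11, which should displace the sulfone of F10 through the oxocarbenium ion (THF, rt) on the face opposite the two methyl groups and give 24 directly.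

**Further compounds**

F1 | step 5 | methyl 2-[2-(benzyloxy)-5-bromophenyl]acetate | COC(=O)Cc1cc(Br)ccc1OCc1ccccc1
F2 | step 5 | 2-[2-(benzyloxy)-5-bromophenyl]acetic acid | OC(=O)Cc1cc(Br)ccc1OCc1ccccc1
F3 | step 5 | (4R)-4-benzyl-3-{2-[2-(benzyloxy)-5-bromophenyl]acetyl}oxazolidin-2-one | O=C(Cc1cc(Br)ccc1OCc1ccccc1)N1[C@H](Cc2ccccc2)COC1=O
F4 | step 5 | (4R)-4-benzyl-3-{(2R)-2-[2-(benzyloxy)-5-bromophenyl]-3-[4-(benzyloxy)phenyl]propanoyl}oxazolidin-2-one | O=C([C@H](Cc1ccc(OCc2ccccc2)cc1)c1cc(Br)ccc1OCc1ccccc1)N1[C@H](Cc2ccccc2)COC1=O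
F5 | step 5 | (2R)-2-[2-(benzyloxy)-5-bromophenyl]-3-[4-(benzyloxy)phenyl]propan-1-ol | OC[C@H](Cc1ccc(OCc2ccccc2)cc1)c1cc(Br)ccc1OCc1ccccc1
F6 | step 5 | (2R)-2-[2-(benzyloxy)-5-bromophenyl]-3-[4-(benzyloxy)phenyl]propyl 4-methylbenzenesulfonate | Cc1ccc(cc1)S(=O)(=O)OC[C@H](Cc1ccc(OCc2ccccc2)cc1)c1cc(Br)ccc1OCc1ccccc1
F7 | step 9 | 2-[(2R)-1-(4-hydroxyphenyl)propan-2-yl]phenol | C[C@H](Cc1ccc(O)cc1)c1ccccc1O
F8 | step 9 | 1-(benzyloxy)-2-[(2R)-1-[4-(benzyloxy)phenyl]propan-2-yl]benzene | C[C@H](Cc1ccc(OCc2ccccc2)cc1)c1ccccc1OCc1ccccc1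
F9 | step 16 | (3R,4S,5S)-5-[4-(benzyloxy)phenyl]-3,4-dimethyloxolan-2-ol (both C2 epimers) | C[C@@H]1[C@H](C)[C@@H](c2ccc(OCc3ccccc3)cc2)OC1O
F10 | step 16 | (3R,4S,5S)-2-(benzenesulfonyl)-5-[4-(benzyloxy)phenyl]-3,4-dimethyloxolane (both C2 epimers) | C[C@@H]1[C@H](C)[C@@H](c2ccc(OCc3ccccc3)cc2)OC1S(=O)(=O)c1ccccc1
F11 | step 16 | {4-(benzyloxy)-3-[(2R)-1-[4-(benzyloxy)phenyl]propan-2-yl]phenyl}zinc bromide | Br[Zn]c1ccc(OCc2ccccc2)c(c1)[C@H](C)Cc1ccc(OCc2ccccc2)cc1
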